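The data were computed for substances that don't exist; the scatter is artificial.

- The reading in violet and teal comes at 15 d, while the spring run, with twice the catalyst charge of either, stops at 40.0 h; I reach for that late reading in the following two ways.

in all of them: substrate 0.50 M; coupling partner 0.475 M

| flask | free catalyst | temperature | remark | time |
|---|---|---|---|---|
| spring | 6.4 mM | 25 °C | run made earlier |  |
| violet | 3.2 mM | 25 °C |  | 15 d |
| teal | 3.2 mM | 35 °C |  | 15 d |

spring run (percent of the substrate charged)

| time / h | catalyst intermediate C / % | product / % | substrate / % | catalyst intermediate B / % |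
|---|---|---|---|---|
| 3.00 | 2.1 | 18.0 | 81.9 | 0 |
| 4.00 | 0 | 23.0 | 78.6 | 0.8 |
| 6.00 | 0 | 28.8 | 68.4 | 0 |
| 10.0 | 0 | 41.1 | 57.5 | 0 |
| 15.0 | 0.4 | 53.0 | 47.0 | 0 |
| 25.0 | 1.0 | 66.4 | 31.0 | 1.2 |
| 40.0 | 0.3 | 81.4 | 18.7 | 0 |

(standard deviation of a reading: 1 percentage point)

- the earlier runs do not show what temperature does; that part of a forecast is a guess
- no earlier run changes the charge of free catalyst; that part of a forecast is a guess

* which of these there is most of at the end, counted by the substrate in it, violet (substrate / product / catalyst intermediate C / catalyst intermediate B)
* which of these there is most of at the end, counted by the substrate in it, teal (substrate / product / catalyst intermediate C / catalyst intermediate B)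
* how much there is at the end of the one of these that leads, in percent of the substrate charged: violet
* how much there is at the end of the one of these that leads, in percent of the substrate charged: teal

- The first way counts. At 15.0 h the spring run reads 47.0% substrate and 53.0% product, which sum to 100%, so I assume that each product takes one substrate and one coupling partner. The coupling partner is charged at 95.0% of the substrate, and I call this fraction the ceiling: the partner charge over the substrate charge, the most product a one-to-one coupling can give when the partner is the limiting reagent.

- The second way uses a clock. Let a be the fraction of substrate left and g the excess 5.00%. If the rate goes as a(a − g), then ln((a − g)/a) falls in a straight line with slope gκ, and the spring reading at 40.0 h gives κ = 0.130 h⁻¹.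

- I guess that rate follows the catalyst charge, so violet's 15 d counts as 180 h of spring time, and my first round gives 92.9% product.

- The two ways part, and the clock cheats: the last spring interval, from 25.0 h to 40.0 h, reads κ = 0.180 h⁻¹, higher than my first value. Going round again from the last reading with this κ gives 93.7%, nearer the ceiling than the first round.

- The ceiling contains neither time nor temperature, and teal has the same charges, so I commit to product leading in both flasks, just under 95.0% in violet and in teal, where the effect of warming is a guess.

- The forecast says product at 91% in violet and product at 93.5% in teal, on the ground that the partner “caps product near 95% if coupling is 1:1”. Its violet figure lies 2.7 percentage points below my second round.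

- The flasks give product at 94.5% in violet and product at 94.5% in teal, so the forecast is right within its margins.

    coupling partner + free catalyst → catalyst intermediate A (k = 1.34 M⁻¹ min⁻¹, Ea = 42.0 kJ mol⁻¹)
    substrate + catalyst intermediate A ⇌ catalyst intermediate B (K = 20.7 M⁻¹, k = 0.251 M⁻¹ min⁻¹, Ea = 71.0 kJ mol⁻¹, ΔH = −26.0 kJ mol⁻¹)
    catalyst intermediate B ⇌ catalyst intermediate C (K = 2.11, k = 6.26 min⁻¹, Ea = 84.0 kJ mol⁻¹, ΔH = −53.0 kJ mol⁻¹)
    catalyst intermediate C ⇌ free catalyst + product (K = 0.420 M, k = 4.04 min⁻¹, Ea = 70.0 kJ mol⁻¹, ΔH = 20.0 kJ mol⁻¹)
    2 catalyst intermediate A ⇌ resting dimer (K = 180 M⁻¹, k = 0.196 M⁻¹ min⁻¹, Ea = 52.0 kJ mol⁻¹, ΔH = −27.0 kJ mol⁻¹)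
    (constants at 25 °C)

- In violet, half of the turnover from substrate and catalyst intermediate A to catalyst intermediate B is done by 0.957 d, far earlier than the reading at 15 d, and at 7.50 d the coupling partner is down to 0.0940% of its own charge. At the reading, violet's product stands 0.50 points under the ceiling. A flask like violet but charged with 2.0 M of substrate has a ceiling of 23.8%, and it ends with 0% of its coupling partner and 23.6% product.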